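## Retrosynthetic overview

1. Feature: in the tetrasubstituted pyrrole ring, the edge N1–C5 with its acetyl group is the skeleton of aminoacetone (H2N–CH2–COCH3). The chain C2(CO2H)–C3(indol-3-yl)–C4(indol-3-yl) is a 3,4-di(indolyl)-2-oxobut-3-enoate.
2. The carboxylic acid and the second indole N–H are released last, from a methyl ester and an N-Boc group, in one basic operation.
3. The pyrrole is the only ring that is built, since both indole rings are bought. It is cut at N1–C2 (imine condensation) and at C4–C5 (1,5-electrocyclisation of a 2-azapentadienyl anion), followed by loss of two hydrogens.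
4. The enone is cut at C3=C4 (Knoevenagel) into 1-Boc-indole-3-carbaldehyde and methyl indol-3-ylpyruvate, which is made from the acid.

Key step: step 3

Remark: pyrrole numbering (N1, C2 bearing the carboxyl group, C5 bearing the acetyl group) is also used for the open-chain precursors. Arylpyruvates are drawn in the keto form although the enol should prevail. The target has no stereocentre.

## Route

Step 1
Reactants: 1 indole-3-pyruvic acid
Product: 2 methyl 3-(1H-indol-3-yl)-2-oxopropanoate
Conditions: MeI (1.2 equiv), KHCO3 (1.1 equiv), DMF, 0 °C to rt, Ar, dark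
Reagents that add atoms: iodomethane (MeI), CI
Why: Carboxylate O-alkylation (SN2): the weak base KHCO3 ionises only the carboxylic acid, so MeI methylates the carboxylate and leaves the enol and the indole N–H alone.

Step 2
Reactants: 2 methyl 3-(1H-indol-3-yl)-2-oxopropanoate; 3 tert-butyl 3-formyl-1H-indole-1-carboxylate
Product: 4 methyl (E)-4-[1-(tert-butoxycarbonyl)indol-3-yl]-3-(1H-indol-3-yl)-2-oxobut-3-enoate
Conditions: piperidine (0.2 equiv), AcOH (0.2 equiv), 4 Å MS, toluene, 80 °C, Ar
Reagents that add atoms: none
Why: Knoevenagel condensation with removal of water: the CH2 group of 2 is activated by the keto ester and the indole, the Boc group of 3 switches off the vinylogous-amide deactivation of the formyl group, and conjugation with both indoles drives dehydration to the less strained E-alkene (Boc-indolyl trans to the keto carbon).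

Step 3
Reactants: 4 methyl (E)-4-[1-(tert-butoxycarbonyl)indol-3-yl]-3-(1H-indol-3-yl)-2-oxobut-3-enoate; 5 aminoacetone hydrochloride
Product: 10 methyl 5-acetyl-4-[1-(tert-butoxycarbonyl)indol-3-yl]-3-(1H-indol-3-yl)-1H-pyrrole-2-carboxylate, via aminoacetone 6 (not isolated), via N-acetonyl imine 7 (not isolated), via 2-azapentadienyl anion 8 (not isolated), via dihydropyrrole 9 (not isolated)
Conditions: 5 (3 equiv, in portions), pyridine, 3 Å MS, 80 °C, Ar; then Cu(OAc)2 (4 equiv), 80 °C, same flask
Reagents that add atoms: none
Why: Proposed new method: pyridine frees only a small stationary amount of 6 from 5, 6 condenses with the C2 keto group of 4 to imine 7, and the N–CH2 group of 7, acidified by the acetyl group and by the α-imino ester, loses a proton to give the 2-azapentadienyl anion 8 (C5–N1–C2–C3–C4, six π electrons). The pyrrole ring closes by thermal disrotatory 1,5-electrocyclisation of 8, which joins C5 to C4 in a pericyclic mode and so is not subject to the poor 5-endo-trig geometry of a plain Michael closure; protonation gives 9, and two equivalents of Cu(OAc)2 (divalent copper going to monovalent copper) take away H-4 and H-5, so that aromatisation to 10 drains all preceding equilibria. The closest known reaction type is the one-pot condensation, 1,5-electrocyclisation and Cu(OAc)2 or DDQ dehydrogenation of chalcone-type enones with glycine ester or aminoacetonitrile hydrochloride in pyridine; not yet shown are an α-amino ketone as amine partner and a 2-oxobut-3-enoate as enone partner. The acetyl group makes 7 far more acidic than a glycinate imine, so much more anion is present under the same weak base, which should outweigh its lower nucleophilicity at C5. C4 and C5 of 9 are the only new stereocentres: disrotation of the U-shaped anion with the acetyl and Boc-indolyl groups turned outward should set them cis, C5 can epimerise, and both are erased in 10. The step needs 1,2- rather than 1,4-attack of the amine and cross- rather than self-condensation of 6; the first is secured by the strongly electrophilic keto carbonyl next to the ester, set against a trisubstituted alkene whose terminus is shielded and electronically damped by the indole, and the second by the low level of free amine and the excess of 5.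

Step 4
Reactants: 10 methyl 5-acetyl-4-[1-(tert-butoxycarbonyl)indol-3-yl]-3-(1H-indol-3-yl)-1H-pyrrole-2-carboxylate
Product: 13 5-acetyl-3,4-di(1H-indol-3-yl)-1H-pyrrole-2-carboxylic acid, via N-H methyl ester 11 (not isolated), via lithium carboxylate 12 (not isolated)
Conditions: LiOH·H2O (10 equiv), THF/MeOH/H2O, 60 °C, Ar; then 1 M HCl, 0 °C, to pH 3
Reagents that add atoms: lithium hydroxide, [Li+].[OH-]; water, O
Why: Saponification (BAc2) combined with nucleophilic cleavage of an indole carbamate: the N-Boc group of an indole is an activated carbamate and falls first to give 11, hot hydroxide then hydrolyses the pyrrole ester to 12, the acetyl group carries no leaving group and survives, and cold mild acidification avoids protodecarboxylation.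

## Compound list

1 | indole-3-pyruvic acid, 3-(1H-indol-3-yl)-2-oxopropanoic acid | O=C(O)C(=O)Cc1c[nH]c2ccccc12 | starting material
2 | methyl 3-(1H-indol-3-yl)-2-oxopropanoate (keto form drawn) | COC(=O)C(=O)Cc1c[nH]c2ccccc12 | intermediate
3 | tert-butyl 3-formyl-1H-indole-1-carboxylate | CC(C)(C)OC(=O)n1cc(C=O)c2ccccc12 | starting material
4 | methyl (E)-4-[1-(tert-butoxycarbonyl)indol-3-yl]-3-(1H-indol-3-yl)-2-oxobut-3-enoate | COC(=O)C(=O)/C(=C/c1cn(C(=O)OC(C)(C)C)c2ccccc12)c1c[nH]c2ccccc12 | intermediate
5 | aminoacetone hydrochloride (1-aminopropan-2-one hydrochloride) | CC(=O)CN.Cl | starting material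
6 | aminoacetone (1-aminopropan-2-one, free base) | CC(=O)CN | intermediate (not isolated)
7 | methyl (E)-4-[1-(tert-butoxycarbonyl)indol-3-yl]-3-(1H-indol-3-yl)-2-[(2-oxopropyl)imino]but-3-enoate (C=N geometry labile) | COC(=O)C(=NCC(C)=O)/C(=C/c1cn(C(=O)OC(C)(C)C)c2ccccc12)c1c[nH]c2ccccc12 | intermediate (not isolated)
8 | 2-azapentadienyl anion of 7, deprotonated at the N–CH2 carbon (counter-ion pyridinium) | COC(=O)C(=N[CH-]C(C)=O)/C(=C/c1cn(C(=O)OC(C)(C)C)c2ccccc12)c1c[nH]c2ccccc12 | intermediate (not isolated)
9 | methyl cis-5-acetyl-4-[1-(tert-butoxycarbonyl)indol-3-yl]-3-(1H-indol-3-yl)-4,5-dihydro-1H-pyrrole-2-carboxylate (racemic, one enantiomer drawn, C5 epimerisable) | COC(=O)C1=C(c2c[nH]c3ccccc23)[C@@H](c2cn(C(=O)OC(C)(C)C)c3ccccc23)[C@@H](C(C)=O)N1 | intermediate (not isolated)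
10 | methyl 5-acetyl-4-[1-(tert-butoxycarbonyl)indol-3-yl]-3-(1H-indol-3-yl)-1H-pyrrole-2-carboxylate | COC(=O)c1[nH]c(C(C)=O)c(-c2cn(C(=O)OC(C)(C)C)c3ccccc23)c1-c1c[nH]c2ccccc12 | intermediate
11 | methyl 5-acetyl-3,4-di(1H-indol-3-yl)-1H-pyrrole-2-carboxylate | COC(=O)c1[nH]c(C(C)=O)c(-c2c[nH]c3ccccc23)c1-c1c[nH]c2ccccc12 | intermediate (not isolated)
12 | lithium 5-acetyl-3,4-di(1H-indol-3-yl)-1H-pyrrole-2-carboxylate | [Li+].CC(=O)c1[nH]c(C(=O)[O-])c(-c2c[nH]c3ccccc23)c1-c1c[nH]c2ccccc12 | intermediate (not isolated)
13 | 5-acetyl-3,4-di(1H-indol-3-yl)-1H-pyrrole-2-carboxylic acid | CC(=O)c1[nH]c(C(=O)O)c(-c2c[nH]c3ccccc23)c1-c1c[nH]c2ccccc12 | target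

## Step count

Total step count: 4. Longest linear sequence: 4 steps (1 → 2 → 4 → 10 → 13).

## Steps most likely to fail

**1. Step 3 (Proposed new method).**
- What may go wrong:
  - Self-condensation of the liberated amine may outrun imine formation.
  - The amine may add in conjugate fashion and then lactamise onto the methyl ester.
  - The imine may be lost by a prototropic shift (transamination).
  - The strongly stabilised anion may close too slowly.
  - The Boc group may be lost by aminolysis before ring closure.
- Fallback (known chemistry, Paal–Knorr logic in place of the electrocyclisation): it sets out from 2 and comes back at 11. Oxidative enolate dimerisation of 2 (NaH, THF, 0 °C; I2, 0.5 equiv, −78 °C to rt) should give dimethyl 3,4-di(1H-indol-3-yl)-2,5-dioxohexanedioate F1. This is condensed crude with NH4OAc in MeOH to dimethyl 3,4-di(1H-indol-3-yl)-1H-pyrrole-2,5-dicarboxylate F2. One equivalent of KOH (THF/MeOH/H2O, 50 °C) should desymmetrise F2 to 5-(methoxycarbonyl)-3,4-di(1H-indol-3-yl)-1H-pyrrole-2-carboxylic acid F3, because the carboxylate formed first shields the second ester. EDC·HCl, HOBt, MeNH(OMe)·HCl and iPr2NEt in DMF turn it into methyl 3,4-di(1H-indol-3-yl)-5-[methoxy(methyl)carbamoyl]-1H-pyrrole-2-carboxylate F4. MeMgBr (5 equiv, three of them consumed by the N–H groups, THF, −20 to 0 °C) adds to the chelating Weinreb amide to give 11, which the LiOH treatment of step 4 carries on to 13.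

**2. Step 2.**
- What may go wrong:
  - The aldol adduct may lactonise onto the methyl ester instead of dehydrating.
  - Piperidine may cleave the Boc group of the aldehyde by aminolysis.
  - The enolised pyruvate may be degraded by air oxidation.
- Fallback (the C3–indolyl bond is made by cross-coupling, instead of the C3=C4 bond by condensation): it sets out from 3 and comes back at 4. Wittig olefination of 3 with methyl 2-oxo-3-(triphenylphosphoranylidene)propanoate (toluene, 80 °C) should give methyl (E)-4-[1-(tert-butoxycarbonyl)indol-3-yl]-2-oxobut-3-enoate F5. Br2 (CH2Cl2, −78 °C) adds anti to the alkene, the indole C2 position being deactivated by Boc and the acceptor chain, to give methyl rac-(3R*,4S*)-3,4-dibromo-4-[1-(tert-butoxycarbonyl)indol-3-yl]-2-oxobutanoate F6. Et3N in the same flask removes HBr to give methyl (Z)-3-bromo-4-[1-(tert-butoxycarbonyl)indol-3-yl]-2-oxobut-3-enoate F7. Suzuki–Miyaura coupling of F7 with 3-(4,4,5,5-tetramethyl-1,3,2-dioxaborolan-2-yl)-1H-indole (Pd(PPh3)4, K3PO4, dioxane/H2O, 70 °C) proceeds with retention at the alkene and delivers 4.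

**3. Step 4.**
- What may go wrong:
  - Saponification may be sluggish because deprotonation of the pyrrole N–H deactivates the ester.
  - Forcing conditions may cause aldol-type self-condensation at the acetyl group.
  - The acid may protodecarboxylate during acidification.
- Fallback (the two groups are removed one after the other, and the ester is cut at the O–CH3 bond instead of at the acyl carbon): it sets out from 10 and comes back at 13, passing through 11 and 12. K2CO3 in MeOH at rt removes the Boc group by methanolysis, and 11 is isolated. LiI (10 equiv) in pyridine at reflux demethylates 11 by SN2 attack of iodide on the methyl group and gives 12 without any hydroxide. Cold dilute HCl then sets 13 free. No compound outside the compound list arises on this way (F0).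

## Further compounds

F1 | step 3 | dimethyl 3,4-di(1H-indol-3-yl)-2,5-dioxohexanedioate (mixture of dl and meso forms, both centres erased in F2) | COC(=O)C(=O)C(c1c[nH]c2ccccc12)C(c1c[nH]c2ccccc12)C(=O)C(=O)OC
F2 | step 3 | dimethyl 3,4-di(1H-indol-3-yl)-1H-pyrrole-2,5-dicarboxylate | COC(=O)c1[nH]c(C(=O)OC)c(-c2c[nH]c3ccccc23)c1-c1c[nH]c2ccccc12
F3 | step 3 | 5-(methoxycarbonyl)-3,4-di(1H-indol-3-yl)-1H-pyrrole-2-carboxylic acid | COC(=O)c1[nH]c(C(=O)O)c(-c2c[nH]c3ccccc23)c1-c1c[nH]c2ccccc12
F4 | step 3 | methyl 3,4-di(1H-indol-3-yl)-5-[methoxy(methyl)carbamoyl]-1H-pyrrole-2-carboxylate | COC(=O)c1[nH]c(C(=O)N(C)OC)c(-c2c[nH]c3ccccc23)c1-c1c[nH]c2ccccc12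
F5 | step 2 | methyl (E)-4-[1-(tert-butoxycarbonyl)indol-3-yl]-2-oxobut-3-enoate | COC(=O)C(=O)/C=C/c1cn(C(=O)OC(C)(C)C)c2ccccc12
F6 | step 2 | methyl rac-(3R*,4S*)-3,4-dibromo-4-[1-(tert-butoxycarbonyl)indol-3-yl]-2-oxobutanoate (one enantiomer drawn) | COC(=O)C(=O)[C@H](Br)[C@H](Br)c1cn(C(=O)OC(C)(C)C)c2ccccc12
F7 | step 2 | methyl (Z)-3-bromo-4-[1-(tert-butoxycarbonyl)indol-3-yl]-2-oxobut-3-enoate | COC(=O)C(=O)/C(Br)=C/c1cn(C(=O)OC(C)(C)C)c2ccccc12
F0 | step 4 | none | none
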